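**Retrosynthetic overview**

1. The target is read as ent-fisetinidol-(4α→6)-ent-fisetinidol-(4α→8)-catechin-(6→4α)-ent-fisetinidol (each ent-fisetinidol unit 2S,3R, 2,3-trans-3,4-cis). The three C4–aryl bonds are cut, and the catechin unit comes unchanged from (+)-catechin.
2. Each ent-fisetinidol unit is traced through its 2,4-trans-4-arylflavan-3-one to an aromatic C–H and one building block, the 2-aryl-3-(diethoxymethyl)-2,3-dihydrobenzofuran-3-ol 10 (as bromide 11 or chloride 12).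
3. Enabling feature: in 10–12 the carbinol carbon C3 of the five-membered ring O1–C2–C3–C3a–C7a carries the acetal carbon and the ring A carbon C3a, which is para to the 6-benzyloxy group and ortho to O1. Once the acetal carbon has arylated the partner and is cationic, C3a shifts from C3 to it, C3 becomes a ketone, and the five-membered ring becomes the pyran ring O1–C2–C3–C4–C4a–C8a.
4. Order of ring formation: dihydrobenzofuran ring of the building block (alkyne → alkenyl boronate → stilbene-type alkene → epoxide → 5-exo opening); then the pyran ring of unit B at catechin C8, the pyran ring of unit D at catechin C6, and the pyran ring of unit A at C6 of unit B. Halogens at C6 of the new units are temporary blockers (Br on B is removed by Br/Li exchange, Cl on D and A in the final hydrogenolysis).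
5. Stereocontrol: C2 from the Shi epoxidation and the inverting epoxide opening; C4 from the rearrangement (trans to the 2-aryl group); C3 from hydride attack anti to the quasi-axial 4-aryl group.

Key step: step 12

Remark: 4-bromo-1,2-bis(benzyloxy)benzene, 3,3-diethoxyprop-1-yne, 5-(benzyloxy)-2-bromophenol and (+)-catechin are taken as commercially available.

**Route**

Step 1
Reactants: 1 4-bromo-1,2-bis(benzyloxy)benzene; 2 3,3-diethoxyprop-1-yne
Product: 3 1,2-bis(benzyloxy)-4-(3,3-diethoxyprop-1-yn-1-yl)benzene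
Conditions: Pd(PPh3)2Cl2 (3 mol%), CuI (5 mol%), Et3N, DMF, 70 °C
Reagents that add atoms: none
Why: Sonogashira coupling of an aryl bromide with a terminal alkyne; the acetal tolerates the basic medium.

Step 2
Reactants: 3 1,2-bis(benzyloxy)-4-(3,3-diethoxyprop-1-yn-1-yl)benzene
Product: 4 2-[(1Z)-1-[3,4-bis(benzyloxy)phenyl]-3,3-diethoxyprop-1-en-2-yl]-4,4,5,5-tetramethyl-1,3,2-dioxaborolane
Conditions: B2pin2 (1.1 equiv), CuCl (5 mol%), Xantphos (5 mol%), NaOtBu (10 mol%), MeOH (2 equiv), THF, rt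
Reagents that add atoms: bis(pinacolato)diboron, CC1(C)OB(OC1(C)C)B1OC(C)(C)C(C)(C)O1
Why: Copper-catalysed formal hydroboration (syn borylcupration, then protonation by MeOH); boron should go to the carbon β to the aryl group because the alkenylcopper prefers the benzylic carbon, and syn addition fixes the geometry with the aryl group cis to the acetal carbon.

Step 3
Reactants: 5 5-(benzyloxy)-2-bromophenol
Product: 6 5-(benzyloxy)-2-bromophenyl 2,2-dimethylpropanoate
Conditions: t-BuCOCl, Et3N, DMAP (cat.), CH2Cl2, 0 °C → rt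
Reagents that add atoms: pivaloyl chloride, CC(C)(C)C(=O)Cl
Why: Acylation of the phenol; the pivalate protects it from the oxidant of step 5 and is removed in step 6.

Step 4
Reactants: 4 alkenyl boronate; 6 5-(benzyloxy)-2-bromophenyl 2,2-dimethylpropanoate
Product: 7 5-(benzyloxy)-2-[(1Z)-1-[3,4-bis(benzyloxy)phenyl]-3,3-diethoxyprop-1-en-2-yl]phenyl 2,2-dimethylpropanoate (the two aryl groups trans)
Conditions: Pd(OAc)2 (3 mol%), SPhos (6 mol%), K3PO4, toluene/H2O, 70 °C
Reagents that add atoms: none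
Why: Suzuki–Miyaura coupling with retention of alkene geometry, which places the two aryl groups trans as in a trans-stilbene.

Step 5
Reactants: 7 stilbene-type alkene
Product: 8 5-(benzyloxy)-2-[(2R,3R)-3-[3,4-bis(benzyloxy)phenyl]-2-(diethoxymethyl)oxiran-2-yl]phenyl 2,2-dimethylpropanoate
Conditions: D-fructose-derived ketone catalyst 1,2:4,5-di-O-isopropylidene-β-D-erythro-2,3-hexodiulo-2,6-pyranose (30 mol%), Oxone (2KHSO5·KHSO4·K2SO4), K2CO3, Bu4NHSO4 (cat.), MeCN/dimethoxymethane/aq. Na2B4O7 buffer (pH 10.5), 0 °C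
Reagents that add atoms: potassium peroxymonosulfate, [K+].[O-]S(=O)(=O)OO
Why: Shi epoxidation; the dioxirane of the D-fructose-derived ketone should attack the trans-stilbene-type trisubstituted alkene through the spiro transition state on the face that makes the aryl-bearing carbon R, so both epoxide stereocentres are set by the catalyst.

Step 6
Reactants: 8 epoxy pivalate
Product: 10 (2S,3R)-6-(benzyloxy)-2-[3,4-bis(benzyloxy)phenyl]-3-(diethoxymethyl)-2,3-dihydro-1-benzofuran-3-ol, via potassium phenoxide 9 (not isolated)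
Conditions: K2CO3, MeOH/THF, rt → 40 °C
Reagents that add atoms: none
Why: Methanolysis of the pivalate frees the phenoxide, which opens the epoxide at the benzylic carbon in a 5-exo-tet substitution with inversion (R becomes 2S), leaving the epoxide oxygen as the tertiary 3-OH trans to the 2-aryl group.

Step 7
Reactants: 10 hydroxy acetal
Product: 11 (2S,3R)-6-(benzyloxy)-2-[3,4-bis(benzyloxy)phenyl]-5-bromo-3-(diethoxymethyl)-2,3-dihydro-1-benzofuran-3-ol
Conditions: NBS (1.05 equiv), MeCN, −20 → 0 °C, dark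
Reagents that add atoms: N-bromosuccinimide, BrN1C(=O)CCC1=O
Why: Electrophilic aromatic bromination at C5, the position para to O1 and ortho to the 6-benzyloxy group and so the most activated one.

Step 8
Reactants: 10 hydroxy acetal
Product: 12 (2S,3R)-6-(benzyloxy)-2-[3,4-bis(benzyloxy)phenyl]-5-chloro-3-(diethoxymethyl)-2,3-dihydro-1-benzofuran-3-ol
Conditions: NCS (1.05 equiv), DMF, rt
Reagents that add atoms: N-chlorosuccinimide, ClN1C(=O)CCC1=O
Why: Electrophilic aromatic chlorination at the same doubly activated position C5.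

Step 9
Reactants: 13 (+)-catechin
Product: 14 5,7,3',4'-tetra-O-benzyl-(+)-catechin
Conditions: BnBr (4.4 equiv), K2CO3, DMF, 0 °C → rt
Reagents that add atoms: benzyl bromide, BrCc1ccccc1
Why: Williamson etherification of the four phenols; the aliphatic 3-OH is not deprotonated by K2CO3 and stays free.

Step 10
Reactants: 11 bromo hydroxy acetal; 14 5,7,3',4'-tetra-O-benzyl-(+)-catechin (3 equiv)
Product: 16 (2S,4S)-7-(benzyloxy)-2-[3,4-bis(benzyloxy)phenyl]-6-bromo-4-(5,7,3',4'-tetra-O-benzylcatechin-8-yl)chroman-3-one (2,4-trans), via ethyl ether adduct 15 (not isolated)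
Conditions: TMSOTf (0.3 equiv), 4 Å MS, CH2Cl2, −78 → −30 °C; Et3N quench
Reagents that add atoms: none
Why: Proposed new method: the acetal of 11 is ionised to an oxocarbenium ion that alkylates C8 of 14 (the position benzylated catechin offers to flavan-4-yl cations), the benzylic ether 15 ionises again and the ring A carbon shifts from the carbinol carbon to the cation with ring expansion to the chromanone, the new C4 centre forming trans to the 2-aryl group as argued in step 12; the closest known reactions are Friedel–Crafts alkylation of polyalkoxyarenes with acetals and the pinacol-type ring expansion of 1-(α-hydroxybenzyl)cycloalkanols, and excess 14 and the bromine at C5 of 11 should suppress double and self-alkylation.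

Step 11
Reactants: 16 ketone dimer
Product: 17 6-bromo-7,3',4'-tri-O-benzyl-ent-fisetinidol-(4α→8)-5,7,3',4'-tetra-O-benzylcatechin (upper unit 2S,3R,4S; 2,3-trans-3,4-cis)
Conditions: NaBH4, CeCl3·7H2O, THF/MeOH, −78 → −40 °C
Reagents that add atoms: none
Why: Luche reduction; hydride should add to C3 from the face opposite the quasi-axial 4-aryl group (axial attack), giving the equatorial 3-OH trans to the 2-aryl and cis to the 4-aryl group, and the weakly basic medium limits enolisation at C4.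

Step 12
Reactants: 17 bromo dimer; 12 chloro hydroxy acetal (1.3 equiv)
Product: 19 (2S,4S)-7-(benzyloxy)-2-[3,4-bis(benzyloxy)phenyl]-6-chloro-chroman-3-one bonded through C4 to C6 of the catechin unit of 17 (2,4-trans), via ethyl ether adduct 18 (not isolated)
Conditions: TMSOTf (0.3 equiv), 4 Å MS, CH2Cl2, −78 → −20 °C; Et3N quench
Reagents that add atoms: none
Why: Proposed new method: TMSOTf ionises the diethyl acetal of 12 to an oxocarbenium ion that alkylates C6 of the catechin unit of 17 (Friedel–Crafts), the trialkoxybenzylic ethyl ether 18 ionises again, and the ring A carbon C3a (para to O-benzyl, ortho to O1) migrates from the carbinol carbon C3 to the cationic carbon while C3 becomes the ketone, so the dihydrofuran ring O1–C2–C3–C3a–C7a is expanded by one carbon to the pyran ring O1–C2–C3–C4–C4a–C8a (closure by 1,2-aryl shift, a pinacol-type ring expansion); if the aryl shift precedes the arylation, the 4-ethoxychroman-3-one so formed can ionise at C4 and alkylate the same position, so both orders converge on 19. The closest known reactions are the Friedel–Crafts alkylation of polyalkoxyarenes with acetals, the pinacol and semipinacol ring expansion of 1-(α-hydroxybenzyl)cycloalkanols, and the Lewis-acid coupling of flavan-4-yl cations with benzylated catechin. The new stereocentre C4 is controlled by C2 and C3 of 12: in the cation the catechin ring should eclipse the small 3-OH and not C2, whose aryl group lies on the face of the migration terminus, so the shift places the new aryl group trans to the 2-aryl group (quasi-axial), which is also the outcome of quasi-axial attack on a flavan-4-yl cation and the arrangement favoured at equilibrium by peri strain. C2 is not touched and the C3 stereocentre of 12 is consumed. The step needs regioselectivity for catechin C6, secured because C8 is substituted and C6 of unit B carries bromine. It also needs the electrophile not to alkylate itself, secured by the chlorine at C5 of 12.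

Step 13
Reactants: 19 ketone trimer
Product: 20 6-bromo-7,3',4'-tri-O-benzyl-ent-fisetinidol-(4α→8)-5,7,3',4'-tetra-O-benzylcatechin-(6→4α)-6-chloro-7,3',4'-tri-O-benzyl-ent-fisetinidol (both upper units 2S,3R; 2,3-trans-3,4-cis)
Conditions: NaBH4, CeCl3·7H2O, THF/MeOH, −78 → −40 °C
Reagents that add atoms: none
Why: Luche reduction as in step 11; hydride attack anti to the quasi-axial 4-aryl group sets C3 of unit D as 3R (3,4-cis, 2,3-trans).

Step 14
Reactants: 20 bromo chloro trimer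
Product: 22 7,3',4'-tri-O-benzyl-ent-fisetinidol-(4α→8)-5,7,3',4'-tetra-O-benzylcatechin-(6→4α)-6-chloro-7,3',4'-tri-O-benzyl-ent-fisetinidol, via aryllithium trialkoxide 21 (not isolated)
Conditions: n-BuLi (4.5 equiv), THF, −78 °C; MeOH, −78 °C
Reagents that add atoms: none
Why: After deprotonation of the three hydroxyls, bromine–lithium exchange at −78 °C is much faster than any reaction of the aryl chloride or the benzyl ethers, and protonation of the aryllithium frees C6–H of unit B.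

Step 15
Reactants: 22 chloro trimer; 12 chloro hydroxy acetal (1.5 equiv)
Product: 24 (2S,4R)-7-(benzyloxy)-2-[3,4-bis(benzyloxy)phenyl]-6-chloro-chroman-3-one bonded through C4 to C6 of unit B of 22 (2,4-trans), via ethyl ether adduct 23 (not isolated)
Conditions: TMSOTf (0.3 equiv), 4 Å MS, CH2Cl2, −78 → −10 °C; Et3N quench
Reagents that add atoms: none
Why: Proposed new method: the same acetal ionisation, Friedel–Crafts alkylation and pinacol-type 1,2-aryl shift with ring expansion as in step 12 (closest known reactions as named there), now at C6 of unit B, the only free position para to a ring oxygen and ortho to a benzyloxy group, since the catechin ring is fully substituted and C6 of unit D is chlorinated; C4 should again form trans to the 2-aryl group.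

Step 16
Reactants: 24 ketone tetramer
Product: 25 6-chloro-7,3',4'-tri-O-benzyl-ent-fisetinidol-(4α→6)-7,3',4'-tri-O-benzyl-ent-fisetinidol-(4α→8)-5,7,3',4'-tetra-O-benzylcatechin-(6→4α)-6-chloro-7,3',4'-tri-O-benzyl-ent-fisetinidol
Conditions: NaBH4, CeCl3·7H2O, THF/MeOH, −78 → −40 °C
Reagents that add atoms: none
Why: Luche reduction as in step 11, setting C3 of unit A as 3R by hydride attack anti to the quasi-axial 4-aryl group.

Step 17
Reactants: 25 protected dichloro tetramer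
Product: 26 ent-fisetinidol-(4α→6)-ent-fisetinidol-(4α→8)-catechin-(6→4α)-ent-fisetinidol (CNP0126838.1)
Conditions: H2 (1 atm), Pd(OH)2/C, Et3N (2.2 equiv), THF/MeOH, rt
Reagents that add atoms: none
Why: Hydrogenolysis of the thirteen benzyl ethers together with hydrodechlorination of the two aryl chlorides (Et3N takes up HCl); no stereocentre is touched.

**Compound list**

1 | 4-bromo-1,2-bis(benzyloxy)benzene | Brc1ccc(OCc2ccccc2)c(OCc2ccccc2)c1 | starting material
2 | 3,3-diethoxyprop-1-yne | CCOC(OCC)C#C | starting material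
3 | 1,2-bis(benzyloxy)-4-(3,3-diethoxyprop-1-yn-1-yl)benzene | CCOC(OCC)C#Cc1ccc(OCc2ccccc2)c(OCc2ccccc2)c1 | intermediate
4 | 2-[(1Z)-1-[3,4-bis(benzyloxy)phenyl]-3,3-diethoxyprop-1-en-2-yl]-4,4,5,5-tetramethyl-1,3,2-dioxaborolane | CCOC(OCC)/C(B1OC(C)(C)C(C)(C)O1)=C\c1ccc(OCc2ccccc2)c(OCc2ccccc2)c1 | intermediate
5 | 5-(benzyloxy)-2-bromophenol | Oc1cc(OCc2ccccc2)ccc1Br | starting material
6 | 5-(benzyloxy)-2-bromophenyl 2,2-dimethylpropanoate | CC(C)(C)C(=O)Oc1cc(OCc2ccccc2)ccc1Br | intermediate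
7 | 5-(benzyloxy)-2-[(1Z)-1-[3,4-bis(benzyloxy)phenyl]-3,3-diethoxyprop-1-en-2-yl]phenyl 2,2-dimethylpropanoate | CCOC(OCC)/C(c1ccc(OCc2ccccc2)cc1OC(=O)C(C)(C)C)=C\c1ccc(OCc2ccccc2)c(OCc2ccccc2)c1 | intermediate
8 | 5-(benzyloxy)-2-[(2R,3R)-3-[3,4-bis(benzyloxy)phenyl]-2-(diethoxymethyl)oxiran-2-yl]phenyl 2,2-dimethylpropanoate | CCOC(OCC)[C@]1(c2ccc(OCc3ccccc3)cc2OC(=O)C(C)(C)C)O[C@@H]1c1ccc(OCc2ccccc2)c(OCc2ccccc2)c1 | intermediate
9 | 5-(benzyloxy)-2-[(2R,3R)-3-[3,4-bis(benzyloxy)phenyl]-2-(diethoxymethyl)oxiran-2-yl]phenol, formed as its potassium salt (not isolated) | CCOC(OCC)[C@]1(c2ccc(OCc3ccccc3)cc2O)O[C@@H]1c1ccc(OCc2ccccc2)c(OCc2ccccc2)c1 | intermediate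
10 | (2S,3R)-6-(benzyloxy)-2-[3,4-bis(benzyloxy)phenyl]-3-(diethoxymethyl)-2,3-dihydro-1-benzofuran-3-ol | CCOC(OCC)[C@@]1(O)c2ccc(OCc3ccccc3)cc2O[C@H]1c1ccc(OCc2ccccc2)c(OCc2ccccc2)c1 | intermediate
11 | (2S,3R)-6-(benzyloxy)-2-[3,4-bis(benzyloxy)phenyl]-5-bromo-3-(diethoxymethyl)-2,3-dihydro-1-benzofuran-3-ol | CCOC(OCC)[C@@]1(O)c2cc(Br)c(OCc3ccccc3)cc2O[C@H]1c1ccc(OCc2ccccc2)c(OCc2ccccc2)c1 | intermediate
12 | (2S,3R)-6-(benzyloxy)-2-[3,4-bis(benzyloxy)phenyl]-5-chloro-3-(diethoxymethyl)-2,3-dihydro-1-benzofuran-3-ol | CCOC(OCC)[C@@]1(O)c2cc(Cl)c(OCc3ccccc3)cc2O[C@H]1c1ccc(OCc2ccccc2)c(OCc2ccccc2)c1 | intermediate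
13 | (+)-catechin (2R,3S) | c1c(O)cc(O)c2c1O[C@H](c1ccc(O)c(O)c1)[C@@H](O)C2 | starting material
14 | 5,7,3',4'-tetra-O-benzyl-(+)-catechin | c1c(OCc3ccccc3)cc(OCc3ccccc3)c2c1O[C@H](c1ccc(OCc3ccccc3)c(OCc3ccccc3)c1)[C@@H](O)C2 | intermediate
15 | ethyl ether adduct of 11 at C8 of 14, epimers at the new ether carbon (not isolated) | CCOC(c1c(OCc3ccccc3)cc(OCc3ccccc3)c2c1O[C@H](c1ccc(OCc3ccccc3)c(OCc3ccccc3)c1)[C@@H](O)C2)[C@@]1(O)c2cc(Br)c(OCc3ccccc3)cc2O[C@H]1c1ccc(OCc3ccccc3)c(OCc3ccccc3)c1 | intermediate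
16 | (2S,4S)-7-(benzyloxy)-2-[3,4-bis(benzyloxy)phenyl]-6-bromo-4-(5,7,3',4'-tetra-O-benzylcatechin-8-yl)chroman-3-one, 2,4-trans | Brc1cc2c(cc1OCc3ccccc3)O[C@@H](c1ccc(OCc3ccccc3)c(OCc3ccccc3)c1)C(=O)[C@@H]2c1c(OCc3ccccc3)cc(OCc3ccccc3)c2c1O[C@H](c1ccc(OCc3ccccc3)c(OCc3ccccc3)c1)[C@@H](O)C2 | intermediate
17 | 6-bromo-7,3',4'-tri-O-benzyl-ent-fisetinidol-(4α→8)-5,7,3',4'-tetra-O-benzylcatechin | Brc1cc2c(cc1OCc3ccccc3)O[C@@H](c1ccc(OCc3ccccc3)c(OCc3ccccc3)c1)[C@H](O)[C@@H]2c1c(OCc3ccccc3)cc(OCc3ccccc3)c2c1O[C@H](c1ccc(OCc3ccccc3)c(OCc3ccccc3)c1)[C@@H](O)C2 | intermediate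
18 | ethyl ether adduct of 12 at C6 of the catechin unit of 17, epimers at the new ether carbon (not isolated) | Brc1cc2c(cc1OCc3ccccc3)O[C@@H](c1ccc(OCc3ccccc3)c(OCc3ccccc3)c1)[C@H](O)[C@@H]2c1c(OCc3ccccc3)c(C(OCC)[C@@]2(O)c3cc(Cl)c(OCc4ccccc4)cc3O[C@H]2c2ccc(OCc3ccccc3)c(OCc3ccccc3)c2)c(OCc3ccccc3)c2c1O[C@H](c1ccc(OCc3ccccc3)c(OCc3ccccc3)c1)[C@@H](O)C2 | intermediate
19 | ketone trimer: unit D as (2S,4S)-6-chloro-2,4-trans-chroman-3-one at catechin C6 of 17 | Brc1cc2c(cc1OCc3ccccc3)O[C@@H](c1ccc(OCc3ccccc3)c(OCc3ccccc3)c1)[C@H](O)[C@@H]2c1c(OCc3ccccc3)c([C@@H]2c3cc(Cl)c(OCc4ccccc4)cc3O[C@@H](c3ccc(OCc4ccccc4)c(OCc4ccccc4)c3)C2=O)c(OCc3ccccc3)c2c1O[C@H](c1ccc(OCc3ccccc3)c(OCc3ccccc3)c1)[C@@H](O)C2 | intermediate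
20 | 6-bromo-7,3',4'-tri-O-benzyl-ent-fisetinidol-(4α→8)-5,7,3',4'-tetra-O-benzylcatechin-(6→4α)-6-chloro-7,3',4'-tri-O-benzyl-ent-fisetinidol | Brc1cc2c(cc1OCc3ccccc3)O[C@@H](c1ccc(OCc3ccccc3)c(OCc3ccccc3)c1)[C@H](O)[C@@H]2c1c(OCc3ccccc3)c([C@@H]2c3cc(Cl)c(OCc4ccccc4)cc3O[C@@H](c3ccc(OCc4ccccc4)c(OCc4ccccc4)c3)[C@@H]2O)c(OCc3ccccc3)c2c1O[C@H](c1ccc(OCc3ccccc3)c(OCc3ccccc3)c1)[C@@H](O)C2 | intermediate
21 | aryllithium at C6 of unit B of 20 with the three hydroxyls as lithium alkoxides (not isolated) | [Li]c1cc2c(cc1OCc3ccccc3)O[C@@H](c1ccc(OCc3ccccc3)c(OCc3ccccc3)c1)[C@H](O[Li])[C@@H]2c1c(OCc3ccccc3)c([C@@H]2c3cc(Cl)c(OCc4ccccc4)cc3O[C@@H](c3ccc(OCc4ccccc4)c(OCc4ccccc4)c3)[C@@H]2O[Li])c(OCc3ccccc3)c2c1O[C@H](c1ccc(OCc3ccccc3)c(OCc3ccccc3)c1)[C@@H](O[Li])C2 | intermediate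
22 | 7,3',4'-tri-O-benzyl-ent-fisetinidol-(4α→8)-5,7,3',4'-tetra-O-benzylcatechin-(6→4α)-6-chloro-7,3',4'-tri-O-benzyl-ent-fisetinidol | c1cc2c(cc1OCc3ccccc3)O[C@@H](c1ccc(OCc3ccccc3)c(OCc3ccccc3)c1)[C@H](O)[C@@H]2c1c(OCc3ccccc3)c([C@@H]2c3cc(Cl)c(OCc4ccccc4)cc3O[C@@H](c3ccc(OCc4ccccc4)c(OCc4ccccc4)c3)[C@@H]2O)c(OCc3ccccc3)c2c1O[C@H](c1ccc(OCc3ccccc3)c(OCc3ccccc3)c1)[C@@H](O)C2 | intermediate
23 | ethyl ether adduct of 12 at C6 of unit B of 22, epimers at the new ether carbon (not isolated) | CCOC(c1cc2c(cc1OCc3ccccc3)O[C@@H](c1ccc(OCc3ccccc3)c(OCc3ccccc3)c1)[C@H](O)[C@@H]2c1c(OCc3ccccc3)c([C@@H]2c3cc(Cl)c(OCc4ccccc4)cc3O[C@@H](c3ccc(OCc4ccccc4)c(OCc4ccccc4)c3)[C@@H]2O)c(OCc3ccccc3)c2c1O[C@H](c1ccc(OCc3ccccc3)c(OCc3ccccc3)c1)[C@@H](O)C2)[C@@]1(O)c2cc(Cl)c(OCc3ccccc3)cc2O[C@H]1c1ccc(OCc3ccccc3)c(OCc3ccccc3)c1 | intermediate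
24 | ketone tetramer: unit A as (2S,4R)-6-chloro-2,4-trans-chroman-3-one at C6 of unit B of 22 | Clc1cc2c(cc1OCc3ccccc3)O[C@@H](c1ccc(OCc3ccccc3)c(OCc3ccccc3)c1)C(=O)[C@@H]2c1cc2c(cc1OCc3ccccc3)O[C@@H](c1ccc(OCc3ccccc3)c(OCc3ccccc3)c1)[C@H](O)[C@@H]2c1c(OCc3ccccc3)c([C@@H]2c3cc(Cl)c(OCc4ccccc4)cc3O[C@@H](c3ccc(OCc4ccccc4)c(OCc4ccccc4)c3)[C@@H]2O)c(OCc3ccccc3)c2c1O[C@H](c1ccc(OCc3ccccc3)c(OCc3ccccc3)c1)[C@@H](O)C2 | intermediate
25 | 6-chloro-7,3',4'-tri-O-benzyl-ent-fisetinidol-(4α→6)-7,3',4'-tri-O-benzyl-ent-fisetinidol-(4α→8)-5,7,3',4'-tetra-O-benzylcatechin-(6→4α)-6-chloro-7,3',4'-tri-O-benzyl-ent-fisetinidol | Clc1cc2c(cc1OCc3ccccc3)O[C@@H](c1ccc(OCc3ccccc3)c(OCc3ccccc3)c1)[C@H](O)[C@@H]2c1cc2c(cc1OCc3ccccc3)O[C@@H](c1ccc(OCc3ccccc3)c(OCc3ccccc3)c1)[C@H](O)[C@@H]2c1c(OCc3ccccc3)c([C@@H]2c3cc(Cl)c(OCc4ccccc4)cc3O[C@@H](c3ccc(OCc4ccccc4)c(OCc4ccccc4)c3)[C@@H]2O)c(OCc3ccccc3)c2c1O[C@H](c1ccc(OCc3ccccc3)c(OCc3ccccc3)c1)[C@@H](O)C2 | intermediate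
26 | ent-fisetinidol-(4α→6)-ent-fisetinidol-(4α→8)-catechin-(6→4α)-ent-fisetinidol (CNP0126838.1) | Oc1ccc2c(c1)O[C@@H](c1ccc(O)c(O)c1)[C@H](O)[C@@H]2c1cc2c(cc1O)O[C@@H](c1ccc(O)c(O)c1)[C@H](O)[C@@H]2c1c(O)c([C@@H]2c3ccc(O)cc3O[C@@H](c3ccc(O)c(O)c3)[C@@H]2O)c(O)c2c1O[C@H](c1ccc(O)c(O)c1)[C@@H](O)C2 | target

**Totals**

Total step count: 17. Longest linear sequence: 14 steps (1, 2, 4, 5, 6, 7, 10, 11, 12, 13, 14, 15, 16, 17).

**Steps most likely to fail**

Step 12. Capture of the oxocarbenium ion by the doubly flanked C6 of the catechin unit may be too slow, so that dehydration of the tertiary benzylic carbinol to the aromatic benzofuran, or acid cleavage of the existing interflavan bond, runs ahead of C–C bond formation. The fallback turns the aryl partner into an organometallic and does the ring expansion as a separate pinacol-type step, setting out from 17 and 12. Iodination of 17 at C6 of the catechin unit (N-iodosuccinimide, CH2Cl2, 0 °C) should give the iodo dimer F1. Treatment of 12 with TESOTf and 2,4,6-collidine in CH2Cl2 at 0 °C, then water, should cleave the acetal and silylate the tertiary hydroxyl to give the silyl-protected aldehyde F2. F1 with iPrMgCl·LiCl (3.1 equiv, THF, −40 °C) is deprotonated at its two hydroxyls and undergoes iodine–magnesium exchange, leaving the aryl bromide and chloride. Addition of the arylmagnesium to F2 gives the carbinol F3 as epimers at the new carbinol carbon. Camphorsulfonic acid (cat.) in CH2Cl2 at −40 °C then ionises the benzylic hydroxyl and the ring A carbon shifts with loss of the silyl group, which returns to the route at ketone 19.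

Step 15. The ring of unit B, activated by only two oxygens, may alkylate too slowly, so that the electrophile is lost to dehydration before it is captured. The fallback uses the aryllithium already available, setting out from 20 and 12 and leaving step 14 aside. Compound 20 is converted with n-BuLi (4.2 equiv, THF, −78 °C) into the aryllithium 21, which is not protonated but treated with the silyl-protected aldehyde F2 (made from 12 as described for step 12). Aqueous work-up should give the carbinol F5. Camphorsulfonic acid (cat.) in CH2Cl2 at −40 °C then induces the pinacol-type 1,2-aryl shift with ring expansion and loss of the silyl group, which returns to the route at ketone 24.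

Step 10. The electrophile may be lost by dehydration or over-alkylation of the product at catechin C6 before clean mono-alkylation at C8. The fallback separates the ring expansion from the arylation, setting out from 11 and 14. BF3·OEt2 (1.1 equiv) in CH2Cl2 at −78 °C, without an arene, should convert 11 by the known acyloin-type rearrangement of α-hydroxy acetals into the 4-ethoxychromanone F4 (epimers at C4), the ring expansion now being its own step. F4 is then used as a benzylic ether donor toward 14 (3 equiv) with TMSOTf in CH2Cl2 at −40 → 0 °C, a Friedel–Crafts benzylation of the kind used for 4-alkoxyflavans, which returns to the route at ketone 16.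

Further compounds
F1 | step 12 | 6-bromo-7,3',4'-tri-O-benzyl-ent-fisetinidol-(4α→8)-6-iodo-5,7,3',4'-tetra-O-benzylcatechin | Brc1cc2c(cc1OCc3ccccc3)O[C@@H](c1ccc(OCc3ccccc3)c(OCc3ccccc3)c1)[C@H](O)[C@@H]2c1c(OCc3ccccc3)c(I)c(OCc3ccccc3)c2c1O[C@H](c1ccc(OCc3ccccc3)c(OCc3ccccc3)c1)[C@@H](O)C2
F2 | step 12 | (2S,3R)-6-(benzyloxy)-2-[3,4-bis(benzyloxy)phenyl]-5-chloro-3-[(triethylsilyl)oxy]-2,3-dihydro-1-benzofuran-3-carbaldehyde | O=C[C@@]1(O[Si](CC)(CC)CC)c2cc(Cl)c(OCc3ccccc3)cc2O[C@H]1c1ccc(OCc3ccccc3)c(OCc3ccccc3)c1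
F3 | step 12 | carbinol from the C6-magnesiated catechin unit of F1 and F2, epimers at the carbinol carbon | Brc1cc2c(cc1OCc3ccccc3)O[C@@H](c1ccc(OCc3ccccc3)c(OCc3ccccc3)c1)[C@H](O)[C@@H]2c1c(OCc3ccccc3)c(C(O)[C@@]2(O[Si](CC)(CC)CC)c3cc(Cl)c(OCc4ccccc4)cc3O[C@H]2c2ccc(OCc3ccccc3)c(OCc3ccccc3)c2)c(OCc3ccccc3)c2c1O[C@H](c1ccc(OCc3ccccc3)c(OCc3ccccc3)c1)[C@@H](O)C2
F4 | step 10 | (2S)-7-(benzyloxy)-2-[3,4-bis(benzyloxy)phenyl]-6-bromo-4-ethoxychroman-3-one, epimers at C4 | CCOC1c2cc(Br)c(OCc3ccccc3)cc2O[C@@H](c2ccc(OCc3ccccc3)c(OCc3ccccc3)c2)C1=O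
F5 | step 15 | carbinol from aryllithium 21 and F2, epimers at the carbinol carbon | OC(c1cc2c(cc1OCc3ccccc3)O[C@@H](c1ccc(OCc3ccccc3)c(OCc3ccccc3)c1)[C@H](O)[C@@H]2c1c(OCc3ccccc3)c([C@@H]2c3cc(Cl)c(OCc4ccccc4)cc3O[C@@H](c3ccc(OCc4ccccc4)c(OCc4ccccc4)c3)[C@@H]2O)c(OCc3ccccc3)c2c1O[C@H](c1ccc(OCc3ccccc3)c(OCc3ccccc3)c1)[C@@H](O)C2)[C@@]1(O[Si](CC)(CC)CC)c2cc(Cl)c(OCc3ccccc3)cc2O[C@H]1c1ccc(OCc3ccccc3)c(OCc3ccccc3)c1
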